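**Retrosynthetic overview**

1. Target ⇐ equatorial hydride delivery to a 2,6-cis-oxan-4-one (axial C4–OH) ⇐ syn-hydrogenation of a 6-aryl-2-alkyl-2,3-dihydro-4H-pyran-4-one (C6 set cis to C2, benzyl ethers cleaved in the same operation).
2. C6–aryl bond ⇐ Heck arylation of the 2-substituted dihydropyranone with a benzyl-protected 5-iodo-3-methoxycatechol.
3. Oxane ring and C2 stereocentre ⇐ catalytic enantioselective four-to-six ring expansion of 3-ethoxycyclobutanone with a 3-arylpropanal (aldehyde C=O inserted into the cyclobutanone C2–C3 bond, then loss of ethanol).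
4. 3-Arylpropanal ⇐ Heck reaction of an aryl iodide with allyl alcohol; both aryl iodides ⇐ 4-iodoguaiacol ⇐ catechol (O-methylation, para-iodination; third oxygen by ortho-formylation/Dakin).
5. Ring order: both benzene rings are bought as catechol; the oxane is the only ring made, in the ring-expansion step.

Target stereochemistry as read from the SMILES: (2S,4S,6S), with the two carbon substituents 2,6-cis (diequatorial) and the 4-OH trans to both (axial).

Assumption: 3-ethoxycyclobutan-1-one is bought as a catalogue building block, and the catalyst antipode in step 5 is the one that gives the (S)-pyranone, to be fixed by a first screen (both antipodes are accessible).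

**Route**

Step 1
Reactants: 1 catechol (benzene-1,2-diol)
Product: 2 2-methoxyphenol (guaiacol)
Conditions: MeI (1.0 equiv), K2CO3 (1.0 equiv), acetone, reflux
Reagents that add atoms: iodomethane (CI)
Why: Williamson mono-O-methylation with one equivalent of electrophile; the dimethyl ether and unreacted catechol are removed by base extraction and distillation.

Step 2
Reactants: 2 2-methoxyphenol
Product: 3 4-iodo-2-methoxyphenol
Conditions: NaI, NaOH, aq. NaOCl, MeOH, 0 °C
Reagents that add atoms: sodium iodide ([Na+].[I-])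
Why: Electrophilic aromatic iodination of the phenolate by hypoiodite made in the flask goes para to the phenoxide oxygen, the stronger director, and so fixes the 1,3,4-pattern.

Step 3
Reactants: 3 4-iodo-2-methoxyphenol
Product: 4 1-(benzyloxy)-4-iodo-2-methoxybenzene
Conditions: BnBr, K2CO3, DMF, rt
Reagents that add atoms: benzyl bromide (BrCc1ccccc1)
Why: Williamson benzylation masks the phenol for the acid-catalysed step 5; the ether is cleaved by hydrogenolysis in step 10.

Step 4
Reactants: 4 1-(benzyloxy)-4-iodo-2-methoxybenzene; 5 prop-2-en-1-ol (allyl alcohol)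
Product: 6 3-[4-(benzyloxy)-3-methoxyphenyl]propanal
Conditions: Pd(OAc)2 (3 mol%), Bu4NCl, NaHCO3, DMF, 45 °C
Reagents that add atoms: none
Why: Heck reaction under Jeffery conditions: the aryl–palladium species adds to the terminal alkene carbon, and β-hydride elimination toward the carbinol gives an enol that tautomerises to the saturated aldehyde.

Step 5
Reactants: 6 3-[4-(benzyloxy)-3-methoxyphenyl]propanal; 7 3-ethoxycyclobutan-1-one
Product: 9 (2S)-2-{2-[4-(benzyloxy)-3-methoxyphenyl]ethyl}-2,3-dihydro-4H-pyran-4-one, via 6-ethoxy acetal 8 (not isolated)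
Conditions: chiral imidodiphosphorimidate Brønsted acid (two (S)-3,3'-diaryl-BINOL units on a P(=NSO2CF3)–NH–P(=NSO2CF3) core, 5 mol%), 5 Å molecular sieves, CHCl3, −60 to −30 °C, slow addition of 7; then TFA (cat.), CH2Cl2, 0 °C
Reagents that add atoms: none
Why: Proposed new method: a catalytic enantioselective ring expansion of a 3-alkoxycyclobutanone with an aldehyde. The confined strong acid protonates the strained ketone 7, whose C2–C3 bond opens with push from the ethoxy oxygen to give an enol tethered to an ethoxycarbenium ion paired with the chiral anion. The carbonyl oxygen of 6 adds to that cation, and the resulting O-alkylated aldehyde (a new oxocarbenium ion) is closed by the tethered enol through a chair transition state inside the anion pocket. This C–C bond formation is enantio-determining and sets C2 as S; acetal 8 then loses ethanol to give the vinylogous ester 9. The sequence is stepwise and ionic, not pericyclic. The closest known reactions are the racemic formal [4+2] ring expansion of 3-ethoxycyclobutanones with aldehydes promoted by stoichiometric BF3·OEt2, and asymmetric Prins cyclisations of aldehyde-derived oxocarbenium ions under the same class of confined acids.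

Step 6
Reactants: 3 4-iodo-2-methoxyphenol
Product: 11 2-hydroxy-5-iodo-3-methoxybenzaldehyde, via hydroxymethyl phenol 10 (not isolated)
Conditions: MgCl2, Et3N, (CH2O)n, MeCN, reflux; aq. HCl work-up
Reagents that add atoms: paraformaldehyde (formaldehyde unit, C=O)
Why: Casnati–Skattebøl ortho-formylation: the magnesium phenoxide delivers formaldehyde to the only free ortho position, and the benzylic alkoxide is oxidised by a second formaldehyde through Oppenauer-type hydride transfer.

Step 7
Reactants: 11 2-hydroxy-5-iodo-3-methoxybenzaldehyde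
Product: 13 5-iodo-3-methoxybenzene-1,2-diol, via aryl formate 12 (not isolated)
Conditions: 30% H2O2, NaOH, THF/H2O, 0 °C to rt; then dilute HCl, under N2
Reagents that add atoms: hydrogen peroxide (OO)
Why: Dakin oxidation: hydroperoxide adds to the ortho-hydroxy aldehyde, the aryl group migrates to oxygen and the formate is hydrolysed in the flask, giving the 1,2,3-trioxygenated ring with iodine para to the central oxygen.

Step 8
Reactants: 13 5-iodo-3-methoxybenzene-1,2-diol
Product: 14 1,2-bis(benzyloxy)-5-iodo-3-methoxybenzene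
Conditions: BnBr (2.3 equiv), K2CO3, DMF, 50 °C
Reagents that add atoms: benzyl bromide (BrCc1ccccc1)
Why: Double Williamson benzylation protects the air-sensitive catechol with groups that leave in the same hydrogenation as the other benzyl ether.

Step 9
Reactants: 9 (2S)-2-{2-[4-(benzyloxy)-3-methoxyphenyl]ethyl}-2,3-dihydro-4H-pyran-4-one; 14 1,2-bis(benzyloxy)-5-iodo-3-methoxybenzene
Product: 15 (2S)-6-[3,4-bis(benzyloxy)-5-methoxyphenyl]-2-{2-[4-(benzyloxy)-3-methoxyphenyl]ethyl}-2,3-dihydro-4H-pyran-4-one
Conditions: Pd(OAc)2 (10 mol%), Bu4NBr, KOAc, DMF, 90 °C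
Reagents that add atoms: none
Why: Heck arylation: the aryl–palladium iodide (divalent palladium) inserts into the polarised C5=C6 bond with aryl going to C6 (oxygen-bearing, β to the carbonyl); the C5 palladium enolate epimerises through its oxygen-bound form, and syn β-hydride elimination restores the enone. The weak acetate base leaves C2 and the C3 methylene untouched.

Step 10
Reactants: 15 (2S)-6-[3,4-bis(benzyloxy)-5-methoxyphenyl]-2-{2-[4-(benzyloxy)-3-methoxyphenyl]ethyl}-2,3-dihydro-4H-pyran-4-one
Product: 17 (2S,6S)-2-(3,4-dihydroxy-5-methoxyphenyl)-6-[2-(4-hydroxy-3-methoxyphenyl)ethyl]tetrahydro-4H-pyran-4-one, via tribenzyl cis-ketone 16 (not isolated)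
Conditions: H2 (1 atm), Pd/C (10 wt% palladium metal on carbon), EtOAc, rt; then MeOH added and H2 continued, rt; stopped at the calculated uptake
Reagents that add atoms: none
Why: Heterogeneous hydrogenation delivers hydrogen to the C5=C6 face opposite the C2 side chain, so H-6 ends syn to H-2 and the ring is 2,6-cis (6S), as is usual for 2,6-disubstituted dihydropyran-4-ones. Hydrogenolysis of the three benzyl aryl ethers follows once methanol is added; the cyclic benzylic ether is much slower to cleave.

Step 11
Reactants: 17 (2S,6S)-2-(3,4-dihydroxy-5-methoxyphenyl)-6-[2-(4-hydroxy-3-methoxyphenyl)ethyl]tetrahydro-4H-pyran-4-one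
Product: 18 (2S,4S,6S)-2-(3,4-dihydroxy-5-methoxyphenyl)-6-[2-(4-hydroxy-3-methoxyphenyl)ethyl]tetrahydro-2H-pyran-4-ol
Conditions: LiBH(s-Bu)3 (5 equiv), THF, −78 °C; AcOH/MeOH quench, non-oxidative work-up under N2
Reagents that add atoms: none
Why: Stereoselective ketone reduction: the bulky trialkylborohydride attacks the diequatorial chair ketone from the equatorial direction and gives the axial alcohol (4S, trans to both substituents). Three equivalents are consumed by the phenols, which are carried as lithium phenoxides.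

**Compound list**

1 | catechol (benzene-1,2-diol) | Oc1ccccc1O | starting material
2 | 2-methoxyphenol | COc1ccccc1O | intermediate
3 | 4-iodo-2-methoxyphenol | COc1cc(I)ccc1O | intermediate
4 | 1-(benzyloxy)-4-iodo-2-methoxybenzene | COc1cc(I)ccc1OCc1ccccc1 | intermediate
5 | prop-2-en-1-ol | C=CCO | starting material
6 | 3-[4-(benzyloxy)-3-methoxyphenyl]propanal | COc1cc(CCC=O)ccc1OCc1ccccc1 | intermediate
7 | 3-ethoxycyclobutan-1-one | CCOC1CC(=O)C1 | starting material
8 | (2S)-2-{2-[4-(benzyloxy)-3-methoxyphenyl]ethyl}-6-ethoxytetrahydro-4H-pyran-4-one (both C6 epimers) | COc1cc(CC[C@H]2CC(=O)CC(OCC)O2)ccc1OCc1ccccc1 | intermediate (not isolated)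
9 | (2S)-2-{2-[4-(benzyloxy)-3-methoxyphenyl]ethyl}-2,3-dihydro-4H-pyran-4-one | COc1cc(CC[C@H]2CC(=O)C=CO2)ccc1OCc1ccccc1 | intermediate
10 | 2-(hydroxymethyl)-4-iodo-6-methoxyphenol (as its magnesium salt) | COc1cc(I)cc(CO)c1O | intermediate (not isolated)
11 | 2-hydroxy-5-iodo-3-methoxybenzaldehyde | COc1cc(I)cc(C=O)c1O | intermediate
12 | 2-hydroxy-5-iodo-3-methoxyphenyl formate | COc1cc(I)cc(OC=O)c1O | intermediate (not isolated)
13 | 5-iodo-3-methoxybenzene-1,2-diol | COc1cc(I)cc(O)c1O | intermediate
14 | 1,2-bis(benzyloxy)-5-iodo-3-methoxybenzene | COc1cc(I)cc(OCc2ccccc2)c1OCc1ccccc1 | intermediate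
15 | (2S)-6-[3,4-bis(benzyloxy)-5-methoxyphenyl]-2-{2-[4-(benzyloxy)-3-methoxyphenyl]ethyl}-2,3-dihydro-4H-pyran-4-one | COc1cc(CC[C@H]2CC(=O)C=C(c3cc(OC)c(OCc4ccccc4)c(OCc4ccccc4)c3)O2)ccc1OCc1ccccc1 | intermediate
16 | (2S,6S)-2-[3,4-bis(benzyloxy)-5-methoxyphenyl]-6-{2-[4-(benzyloxy)-3-methoxyphenyl]ethyl}tetrahydro-4H-pyran-4-one | COc1cc(CC[C@H]2CC(=O)C[C@@H](c3cc(OC)c(OCc4ccccc4)c(OCc4ccccc4)c3)O2)ccc1OCc1ccccc1 | intermediate (not isolated)
17 | (2S,6S)-2-(3,4-dihydroxy-5-methoxyphenyl)-6-[2-(4-hydroxy-3-methoxyphenyl)ethyl]tetrahydro-4H-pyran-4-one | COc1cc(CC[C@H]2CC(=O)C[C@@H](c3cc(O)c(O)c(OC)c3)O2)ccc1O | intermediate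
18 | (2S,4S,6S)-2-(3,4-dihydroxy-5-methoxyphenyl)-6-[2-(4-hydroxy-3-methoxyphenyl)ethyl]tetrahydro-2H-pyran-4-ol | COc1cc(CC[C@H]2C[C@H](O)C[C@@H](c3cc(O)c(O)c(OC)c3)O2)ccc1O | target

**Step count and risks**

Total steps: 11. Longest linear sequence: 8 (steps 1, 2, 3, 4, 5, 9, 10, 11; the branch through steps 6, 7, 8 is equally long).

Steps most likely to fail:

Step 5 (the new ring expansion). Risks are low enantioselectivity, acid-induced self-aldol or Friedel–Crafts closure of the electron-rich aldehyde, and slow turnover because of released ethanol. Fallback, from 6 back to 9, with known chemistry: asymmetric hetero-Diels–Alder reaction in its Mukaiyama-aldol form. Aldehyde 6 is treated with Danishefsky's diene (trans-1-methoxy-3-(trimethylsilyloxy)buta-1,3-diene, CO/C=C/C(=C)O[Si](C)(C)C) and a BINOL/Ti(OiPr)4 catalyst (tetravalent titanium, 10 mol%, the BINOL antipode that gives the S product, 4 Å molecular sieves, Et2O, −20 °C). This gives the aldol adduct (1E,5S)-7-[4-(benzyloxy)-3-methoxyphenyl]-5-hydroxy-1-methoxyhept-1-en-3-one F1, which closes with TFA in CH2Cl2, losing methanol, to 9. It also supplies reference material for assigning the configuration of 9 from step 5.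

Step 9 (Heck arylation at C6). Risks are arylation at C5 instead of C6, reductive Heck to the saturated 2,6-trans ketone, or slow β-hydride elimination. Fallback, from 9 and 14 back to 15: iodide 14 is converted with i-PrMgCl·LiCl (THF, −20 °C) into [3,4-bis(benzyloxy)-5-methoxyphenyl]magnesium chloride F2. F2 is added to 9 with CuBr·SMe2 (10 mol%) and TMSCl at −78 °C; conjugate addition is axial, trans to the C2 chain, and the enolate is trapped regiospecifically as (2S,6R)-6-[3,4-bis(benzyloxy)-5-methoxyphenyl]-2-{2-[4-(benzyloxy)-3-methoxyphenyl]ethyl}-4-(trimethylsilyloxy)-3,6-dihydro-2H-pyran F3. Saegusa–Ito oxidation of F3 (Pd(OAc)2, MeCN, rt) places the double bond between C5 and C6 and gives 15; the C6 centre made in the addition is erased and is reset in step 10.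

Step 11 (hydride reduction of the triphenol). Risks are poorly soluble lithium phenoxides, incomplete reduction, and boron residues that are hard to remove without oxidising the catechol. Fallback, from 15 back to 18: 15 is hydrogenated over Pd/C poisoned with Ph2S in EtOAc, which saturates the C5=C6 bond but leaves benzyl ethers, so that 16 is isolated. LiBH(s-Bu)3 (THF, −78 °C, normal oxidative work-up) then gives (2S,4S,6S)-2-[3,4-bis(benzyloxy)-5-methoxyphenyl]-6-{2-[4-(benzyloxy)-3-methoxyphenyl]ethyl}tetrahydro-2H-pyran-4-ol F4. Hydrogenolysis of F4 (H2, Pd/C, EtOAc/MeOH) gives 18.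

**Further compounds**

F1 | step 5 | (1E,5S)-7-[4-(benzyloxy)-3-methoxyphenyl]-5-hydroxy-1-methoxyhept-1-en-3-one | CO/C=C/C(=O)C[C@@H](O)CCc1ccc(OCc2ccccc2)c(OC)c1
F2 | step 9 | [3,4-bis(benzyloxy)-5-methoxyphenyl]magnesium chloride | COc1cc([Mg]Cl)cc(OCc2ccccc2)c1OCc1ccccc1
F3 | step 9 | (2S,6R)-6-[3,4-bis(benzyloxy)-5-methoxyphenyl]-2-{2-[4-(benzyloxy)-3-methoxyphenyl]ethyl}-4-(trimethylsilyloxy)-3,6-dihydro-2H-pyran | COc1cc(CC[C@H]2CC(O[Si](C)(C)C)=C[C@H](c3cc(OC)c(OCc4ccccc4)c(OCc4ccccc4)c3)O2)ccc1OCc1ccccc1
F4 | step 11 | (2S,4S,6S)-2-[3,4-bis(benzyloxy)-5-methoxyphenyl]-6-{2-[4-(benzyloxy)-3-methoxyphenyl]ethyl}tetrahydro-2H-pyran-4-ol | COc1cc(CC[C@H]2C[C@H](O)C[C@@H](c3cc(OC)c(OCc4ccccc4)c(OCc4ccccc4)c3)O2)ccc1OCc1ccccc1
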